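Molar per day was the unit I put the runs into first.

| setting | east | south-west | north-east | flask |
|---|---|---|---|---|
| X | 0.12 M | 0.50 M | 0.25 M | 0.25 M |
| D | 0.50 M | 0.50 M | 0.75 M | 0.500 M |
| Q | 25 mM | 25 mM | 25 mM | 25 mM |
| remark | run made earlier | run made earlier | run made earlier |  |
| time |  |  |  | 4.0 d |

- east (time / d: J / %, X / %): 0.0833: 39.0, 50.5; 0.208: 64.8, 16.7; 0.500: 53.7, 1.7; 1.25: 12.6, 0; 3.00: 1.2, 0
- south-west (time / d: J / %, X / %): 0.0833: 24.2, 71.5; 0.208: 47.1, 39.0; 0.500: 55.5, 4.1; 1.25: 16.2, 0; 3.00: 0.4, 0.3
- north-east (time / d: J / %, X / %): 0.0833: 33.3, 60.7; 0.208: 63.9, 25.8; 0.500: 54.8, 1.0; 1.25: 14.7, 0.2; 3.00: 0, 0.4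

(each reading ± 1 percentage point)

1. when, up to 4.0 d, the flask holds most J
2. the amount of J, in percent of the X charged, at that time



The bench rule says the loss of X is first order, so the rate grows in step with c_X. Over the first reading the east run lost 0.713 M d⁻¹ and the south-west run 1.71 M d⁻¹. The charges differ by a factor 4.17, but the rates differ by less, 2.40. So the rule failed at these charges.

I tried a ceiling instead: rate = V c_X/(K + c_X). The mean c_X values were 0.0903 M and 0.429 M. They gave 0.255 M for K, the c_X at which the rate is half its ceiling, and 2.73 M d⁻¹ for V. Well below K the loss is pseudo-first-order. The flask starts with c_X close to K, so it crosses that border.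

The north-east run, with more D, lost 1.18 M d⁻¹. K and V give 1.20 M d⁻¹, so I dropped D.

That run's J fell at 1.75 d⁻¹. Taking J in the flask near that run's reading of 63.9%, I reckoned its loss at 0.280 M d⁻¹. The use of X falls to that at c_X = 0.0292 M, which I reckoned for 0.282 d.

The forecast said 0.27 d and 66.5%, on the ground that “The maximum comes when formation equals decay”.

The flask gave 64.8% at 0.299 d.

    X + Q → Z (k = 0.290 M⁻¹ min⁻¹)
    D + Z → E (k = 3.10 M⁻¹ min⁻¹)
    E → Q + J (k = 0.0730 min⁻¹)
    J → G (k = 0.00120 min⁻¹)

At 0.299 d the flask held X at 0.0278 M, less than K, and E and Z held 11.5% of the catalyst charged. A neighbouring flask was charged with 0.10 M of Q. I kept K and took V in proportion to Q, which gives 10.9 M d⁻¹. Taking J at the height this neighbouring flask reached, I reckoned its crossing at c_X = 0.00899 M and at 0.0998 d, earlier than 0.282 d. The half-life of J by the passing of J into G alone is 0.40 d, longer than that reckoned time. The neighbouring flask reached 84.7% of J, more than the 64.8% of the flask.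

(Readings and results are calculated on assumed constants; scatter was added.)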